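**Strategy.** The benzo ring (ring A) of the coumarin is built, not bought. Its two meta-related oxygens (O1 on C8a and the C7 methoxy oxygen), C8 between them and C4a bearing the pyranone carbon C4 are the pattern that a vinylketene–ynol ether benzannulation delivers. One operation merges a diazo enone carrying C4 as a dimethyl acetal with a methyl ynol ether that already holds the silyl-protected C1′ stereocentre, its future ketone masked as a methylidene group. This forms C8a–C8, C7–C6 and C4a–C8a and gives the fully substituted phenol. Lactone annulation, alkene cleavage and silyl-to-acyl exchange finish the target.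

Key step: step 8

Locants follow coumarin numbering (O1, C2–C8a); C1′ and C2′ are the side-chain carbons on C8.

Assumption: in the lipase step the linear methoxyethynyl group is taken as the smaller and the branched alkenyl group as the larger carbinol substituent, so the (S)-alcohol is the enantiomer acylated; the configuration of 13 is to be confirmed (Mosher esters) before silylation.

**Step 1**
Reactants: 1 2,2-dimethoxyacetaldehyde (60 wt% aqueous solution); 2 1-(triphenylphosphoranylidene)propan-2-one
Product: 3 (E)-5,5-dimethoxypent-3-en-2-one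
Conditions: CH2Cl2/H2O, 25 °C
Reagents that add atoms: none
Why: Wittig olefination with a ketone-stabilised ylide is reliably (E)-selective and tolerates both the aqueous aldehyde and the acetal.

**Step 2**
Reactants: 3 (E)-5,5-dimethoxypent-3-en-2-one
Product: 5 (E)-1-diazo-5,5-dimethoxypent-3-en-2-one, via trifluoroacetyl diketone 4 (not isolated)
Conditions: LiN(SiMe3)2, THF, −78 °C; CF3CO2CH2CF3; aq. NH4Cl; then 4-AcNHC6H4SO2N3, Et3N, H2O, MeCN, 25 °C
Reagents that add atoms: 4-acetamidobenzenesulfonyl azide, CC(=O)Nc1ccc(cc1)S(=O)(=O)N=[N+]=[N-] (N2 of 5); 2,2,2-trifluoroethyl trifluoroacetate, O=C(OCC(F)(F)F)C(F)(F)F (CF3CO of 4 only)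
Why: Detrifluoroacetylative diazo transfer (kinetic methyl enolate, Claisen trifluoroacetylation, then sulfonyl azide with loss of the activating acyl group) is the standard entry to diazomethyl enones and avoids diazomethane, which would add across the conjugated C=C of an enoyl electrophile.

**Step 3**
Reactants: 6 3-methylbutanal; 7 formaldehyde (37% aqueous)
Product: 8 3-methyl-2-methylidenebutanal
Conditions: pyrrolidine (10 mol %), EtCO2H (10 mol %), i-PrOH, 45 °C
Reagents that add atoms: none
Why: Amine/acid-catalysed Mannich condensation–elimination (α-methylenation of an aldehyde) is a standard route to 2-alkylacroleins.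

**Step 4**
Reactants: 9 2-chloro-1,1-dimethoxyethane; 8 3-methyl-2-methylidenebutanal
Product: 11 rac-1-methoxy-5-methyl-4-methylidenehex-1-yn-3-ol, via lithium methoxyacetylide 10 (not isolated)
Conditions: LiNEt2 (3.1 equiv, from Et2NH/n-BuLi), THF, −10 → 0 °C; then 8, −78 °C; H2O/NaHCO3 work-up
Reagents that add atoms: lithium diethylamide, [Li+].CC[N-]CC (lithium of 10 only)
Why: Double elimination and deprotonation of the chloroacetal gives the alkoxyacetylide, which adds 1,2 to the enal at low temperature (acetylide addition to an aldehyde); the stereocentre forms as a racemate and the non-acidic work-up avoids Meyer–Schuster rearrangement.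

**Step 5**
Reactants: 11 rac-1-methoxy-5-methyl-4-methylidenehex-1-yn-3-ol
Product: 12 (S)-1-methoxy-5-methyl-4-methylidenehex-1-yn-3-yl acetate
Conditions: lipase PS (Burkholderia cepacia, immobilised), vinyl acetate, MTBE, 4 Å MS, 30 °C, to ca. 45% conversion
Reagents that add atoms: vinyl acetate, CC(=O)OC=C
Why: Lipase-catalysed acylative kinetic resolution under neutral anhydrous conditions selects the stereocentre: by the empirical size rule the enantiomer with the slim alkynyl group in the small pocket, here (S), should be acylated, and stopping short of half conversion protects the ee of the ester.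

**Step 6**
Reactants: 12 (S)-1-methoxy-5-methyl-4-methylidenehex-1-yn-3-yl acetate
Product: 13 (S)-1-methoxy-5-methyl-4-methylidenehex-1-yn-3-ol
Conditions: K2CO3 (0.2 equiv), MeOH, 0 °C
Reagents that add atoms: none
Why: Base-catalysed transesterification cleaves the acyl–oxygen bond only, so C3 keeps its configuration, and ynol ethers are stable to mild base.

**Step 7**
Reactants: 13 (S)-1-methoxy-5-methyl-4-methylidenehex-1-yn-3-ol
Product: 14 (S)-tert-butyl[(1-methoxy-5-methyl-4-methylidenehex-1-yn-3-yl)oxy]dimethylsilane
Conditions: TBSCl, imidazole, DMF, 0 → 25 °C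
Reagents that add atoms: tert-butyldimethylsilyl chloride, CC(C)(C)[Si](C)(C)Cl
Why: Imidazole-promoted O-silylation of a secondary alcohol is base-buffered, so the acid-labile ynol ether and the stereocentre are untouched.

**Step 8**
Reactants: 5 (E)-1-diazo-5,5-dimethoxypent-3-en-2-one; 14 (S)-tert-butyl[(1-methoxy-5-methyl-4-methylidenehex-1-yn-3-yl)oxy]dimethylsilane
Product: 18 (S)-2-[1-(tert-butyldimethylsilyloxy)-3-methyl-2-methylidenebutyl]-6-(dimethoxymethyl)-3-methoxyphenol, via vinylketene 15 (not isolated), via 4-alkenylcyclobutenone 16 (not isolated), via dienylketene 17 (not isolated)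
Conditions: 5 (1.2 equiv), hν (254 nm, quartz), degassed ClCH2CH2Cl, 25 °C; then 80 °C
Reagents that add atoms: none
Why: Irradiation expels N2 from 5 and a Wolff shift of the alkenyl group gives vinylketene 15; the ynol ether adds its side-chain-bearing carbon to the ketene carbonyl carbon and closes the four-membered ring of 16 by formal [2+2] cycloaddition (C8a–C8 and C7–C6), the alkenyl group ending on the sp3 carbon of a 4-alkenylcyclobut-2-enone. At 80 °C 16 opens by reversible 4π electrocyclic cleavage to dienylketene 17, whose isomer with the ketene and alkenyl termini cis closes the six-membered carbocycle by 6π electrocyclisation (C4a–C8a) and tautomerises to phenol 18. The closest known reaction type is the Danheiser benzannulation in its photochemical Wolff (diazo ketone) form with alkoxyalkynes, which gives resorcinol monoethers of this pattern. No stereocentre is created: the sp3 centre of 16 is lost on aromatisation, and the silyl-protected, non-enolisable C1′ centre lies outside every bond-forming event under neutral photothermal conditions. The step needs regioselectivity, secured by the polarisation of the ynol ether (its oxygen-bearing carbon becomes C7, so OH and OMe end meta with C8 between them and the acetal carbon ortho to OH), and chemoselectivity for the alkyne over the hindered 1,1-disubstituted alkene, secured by the far higher nucleophilicity of the alkynyl ether; a methyl ynol ether also cannot fragment by retro-ene loss of an alkene on heating.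

**Step 9**
Reactants: 18 (S)-2-[1-(tert-butyldimethylsilyloxy)-3-methyl-2-methylidenebutyl]-6-(dimethoxymethyl)-3-methoxyphenol
Product: 19 (S)-3-[1-(tert-butyldimethylsilyloxy)-3-methyl-2-methylidenebutyl]-2-hydroxy-4-methoxybenzaldehyde
Conditions: PPTS (10 mol %), acetone/H2O (10:1), 25 °C
Reagents that add atoms: water, O
Why: Acid-catalysed acetal hydrolysis is very fast for an electron-rich aryl dimethyl acetal, so a pyridinium acid suffices and the benzylic silyl ether stays in place.

**Step 10**
Reactants: 19 (S)-3-[1-(tert-butyldimethylsilyloxy)-3-methyl-2-methylidenebutyl]-2-hydroxy-4-methoxybenzaldehyde; 20 (triphenylphosphoranylidene)ketene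
Product: 22 (S)-8-[1-(tert-butyldimethylsilyloxy)-3-methyl-2-methylidenebutyl]-7-methoxy-2H-chromen-2-one, via aryl ester phosphorane 21 (not isolated)
Conditions: toluene, 90 °C
Reagents that add atoms: none
Why: The phenol adds to the cumulated ylide (Bestmann ylide) and the resulting ester-stabilised phosphorane undergoes intramolecular Wittig olefination with the ortho aldehyde, which forms the C3=C4 bond cis inside the lactone at moderate temperature and spares the benzylic silyl ether the >200 °C of a thermal cinnamate lactonisation.

**Step 11**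
Reactants: 22 (S)-8-[1-(tert-butyldimethylsilyloxy)-3-methyl-2-methylidenebutyl]-7-methoxy-2H-chromen-2-one
Product: 23 (R)-8-[1-(tert-butyldimethylsilyloxy)-3-methyl-2-oxobutyl]-7-methoxy-2H-chromen-2-one
Conditions: O3, CH2Cl2, −78 °C (Sudan red 7B end point); then PPh3, −78 → 25 °C
Reagents that add atoms: ozone, [O-][O+]=O
Why: Ozonolysis with reductive work-up cleaves the isolated 1,1-disubstituted alkene well before the lactone-conjugated C3=C4 bond, the indicator dye limiting ozone exposure; C1′ is untouched and only its descriptor changes from S to R because the new carbonyl carbon outranks the aryl carbon.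

**Step 12**
Reactants: 23 (R)-8-[1-(tert-butyldimethylsilyloxy)-3-methyl-2-oxobutyl]-7-methoxy-2H-chromen-2-one
Product: 24 (R)-8-(1-hydroxy-3-methyl-2-oxobutyl)-7-methoxy-2H-chromen-2-one
Conditions: HF·pyridine, pyridine, THF, 0 °C
Reagents that add atoms: none
Why: Fluoride-mediated desilylation under buffered, weakly acidic conditions avoids the basic media that would enolise the benzylic α-ketol and erode C1′; the product is used at once.

**Step 13**
Reactants: 24 (R)-8-(1-hydroxy-3-methyl-2-oxobutyl)-7-methoxy-2H-chromen-2-one; 25 3-methylbut-2-enoic acid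
Product: 26 (R)-1-(7-methoxy-2-oxo-2H-chromen-8-yl)-3-methyl-2-oxobutyl 3-methylbut-2-enoate (target)
Conditions: DCC, DMAP (10 mol %), CH2Cl2, 0 → 25 °C
Reagents that add atoms: none
Why: Steglich esterification acylates the hydroxyl without breaking the C1′–O bond (retention), and low temperature with catalytic DMAP limits enolisation at C1′ and deconjugation of the senecioyl group.

**Compound list**
1 | 2,2-dimethoxyacetaldehyde | COC(OC)C=O | starting material
2 | 1-(triphenylphosphoranylidene)propan-2-one | CC(=O)C=P(c1ccccc1)(c1ccccc1)c1ccccc1 | starting material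
3 | (E)-5,5-dimethoxypent-3-en-2-one | COC(OC)/C=C/C(C)=O | intermediate
4 | (E)-1,1,1-trifluoro-7,7-dimethoxyhept-5-ene-2,4-dione | COC(OC)/C=C/C(=O)CC(=O)C(F)(F)F | intermediate (not isolated)
5 | (E)-1-diazo-5,5-dimethoxypent-3-en-2-one | COC(OC)/C=C/C(=O)C=[N+]=[N-] | intermediate
6 | 3-methylbutanal | CC(C)CC=O | starting material
7 | formaldehyde | C=O | starting material
8 | 3-methyl-2-methylidenebutanal | CC(C)C(=C)C=O | intermediate
9 | 2-chloro-1,1-dimethoxyethane | COC(OC)CCl | starting material
10 | lithium methoxyacetylide | [Li]C#COC | intermediate (not isolated)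
11 | rac-1-methoxy-5-methyl-4-methylidenehex-1-yn-3-ol | COC#CC(O)C(=C)C(C)C | intermediate
12 | (S)-1-methoxy-5-methyl-4-methylidenehex-1-yn-3-yl acetate | COC#C[C@@H](OC(C)=O)C(=C)C(C)C | intermediate
13 | (S)-1-methoxy-5-methyl-4-methylidenehex-1-yn-3-ol | COC#C[C@@H](O)C(=C)C(C)C | intermediate
14 | (S)-tert-butyl[(1-methoxy-5-methyl-4-methylidenehex-1-yn-3-yl)oxy]dimethylsilane | COC#C[C@@H](O[Si](C)(C)C(C)(C)C)C(=C)C(C)C | intermediate
15 | (E)-5,5-dimethoxypenta-1,3-dien-1-one | COC(OC)/C=C/C=C=O | intermediate (not isolated)
16 | 2-[(1S)-1-(tert-butyldimethylsilyloxy)-3-methyl-2-methylidenebutyl]-4-[(E)-3,3-dimethoxyprop-1-enyl]-3-methoxycyclobut-2-en-1-one (C4 epimers) | COC1=C([C@@H](O[Si](C)(C)C(C)(C)C)C(=C)C(C)C)C(=O)C1/C=C/C(OC)OC | intermediate (not isolated)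
17 | (3E,5E)-2-[(1S)-1-(tert-butyldimethylsilyloxy)-3-methyl-2-methylidenebutyl]-3,7,7-trimethoxyhepta-1,3,5-trien-1-one | O=C=C([C@@H](O[Si](C)(C)C(C)(C)C)C(=C)C(C)C)/C(OC)=C\C=C\C(OC)OC | intermediate (not isolated)
18 | (S)-2-[1-(tert-butyldimethylsilyloxy)-3-methyl-2-methylidenebutyl]-6-(dimethoxymethyl)-3-methoxyphenol | COC(OC)c1ccc(OC)c(c1O)[C@@H](O[Si](C)(C)C(C)(C)C)C(=C)C(C)C | intermediate
19 | (S)-3-[1-(tert-butyldimethylsilyloxy)-3-methyl-2-methylidenebutyl]-2-hydroxy-4-methoxybenzaldehyde | O=Cc1ccc(OC)c(c1O)[C@@H](O[Si](C)(C)C(C)(C)C)C(=C)C(C)C | intermediate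
20 | (triphenylphosphoranylidene)ketene | O=C=C=P(c1ccccc1)(c1ccccc1)c1ccccc1 | starting material
21 | 6-formyl-3-methoxy-2-[(1S)-1-(tert-butyldimethylsilyloxy)-3-methyl-2-methylidenebutyl]phenyl (triphenylphosphoranylidene)acetate | O=Cc1ccc(OC)c([C@@H](O[Si](C)(C)C(C)(C)C)C(=C)C(C)C)c1OC(=O)C=P(c1ccccc1)(c1ccccc1)c1ccccc1 | intermediate (not isolated)
22 | (S)-8-[1-(tert-butyldimethylsilyloxy)-3-methyl-2-methylidenebutyl]-7-methoxy-2H-chromen-2-one | COc1ccc2ccc(=O)oc2c1[C@@H](O[Si](C)(C)C(C)(C)C)C(=C)C(C)C | intermediate
23 | (R)-8-[1-(tert-butyldimethylsilyloxy)-3-methyl-2-oxobutyl]-7-methoxy-2H-chromen-2-one | COc1ccc2ccc(=O)oc2c1[C@@H](O[Si](C)(C)C(C)(C)C)C(=O)C(C)C | intermediate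
24 | (R)-8-(1-hydroxy-3-methyl-2-oxobutyl)-7-methoxy-2H-chromen-2-one | COc1ccc2ccc(=O)oc2c1[C@@H](O)C(=O)C(C)C | intermediate
25 | 3-methylbut-2-enoic acid | CC(C)=CC(=O)O | starting material
26 | (R)-1-(7-methoxy-2-oxo-2H-chromen-8-yl)-3-methyl-2-oxobutyl 3-methylbut-2-enoate | COc1ccc2ccc(=O)oc2c1[C@@H](OC(=O)C=C(C)C)C(=O)C(C)C | target

**Step count.** Total: 13 steps. Longest linear sequence: 11 steps (steps 3–13, from 3-methylbutanal).

**Steps most likely to fail**

1. Step 8. The cycloaddition of the hindered ynol ether may be slower than self-reaction or secondary photolysis of the short-lived vinylketene. The ynol ether may also be lost to traces of acid from the chlorinated solvent, and the product phenol may be acylated by surplus ketene. Fallback, setting out from 14: the vinylketene is generated thermally and without light from a cyclobutenone, and the C4 carbon is added afterwards. Commercial 3-bromocyclobutanone is dehydrobrominated with n-Bu3N to cyclobut-2-en-1-one F1. Heating F1 with 14 in toluene at 80–110 °C should run the same [2+2]/4π/6π cascade to (S)-2-[1-(tert-butyldimethylsilyloxy)-3-methyl-2-methylidenebutyl]-3-methoxyphenol F2. Magnesium-mediated ortho-formylation (MgCl2, Et3N, paraformaldehyde, MeCN, reflux) at the only free ortho position then gives 19, where the route is rejoined.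

2. Step 5. Acyl transfer may be slow and poorly selective because neither carbinol substituent is small, which caps the ee of the ester (the product side of the resolution). Acetic acid traces may also trigger rearrangement of the hydroxy ynol ether. Fallback, setting out from 11: resolution is replaced by asymmetric reduction. Oxidation with activated MnO2 (CH2Cl2, 0 °C) should give 1-methoxy-5-methyl-4-methylidenehex-1-yn-3-one F3. CBS reduction [(S)-2-methyl-CBS-oxazaborolidine (cat.), catecholborane, toluene, −78 °C], with the slim alkynyl group as the small and the branched alkenyl group as the large substituent, should deliver 13 directly. This replaces steps 5 and 6 and avoids discarding half of the material.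

3. Step 11. Ozone may over-oxidise the pyranone C3=C4 bond or the electron-rich arene once the hindered alkene is consumed, or cleavage may stall before completion. Fallback, setting out from 22: the cleavage is done in two stages. Catalytic dihydroxylation (OsO4 cat., NMO, acetone/H2O), which favours the isolated alkene over the enoate-type C3=C4 bond, should give (R)-8-[1-(tert-butyldimethylsilyloxy)-2-hydroxy-2-(hydroxymethyl)-3-methylbutyl]-7-methoxy-2H-chromen-2-one F4 as inconsequential C2′ epimers. Glycol cleavage with NaIO4 (THF/H2O) then returns to 23.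

**Further compounds**
F1 | step 8 | cyclobut-2-en-1-one | O=C1C=CC1
F2 | step 8 | (S)-2-[1-(tert-butyldimethylsilyloxy)-3-methyl-2-methylidenebutyl]-3-methoxyphenol | COc1cccc(O)c1[C@@H](O[Si](C)(C)C(C)(C)C)C(=C)C(C)C
F3 | step 5 | 1-methoxy-5-methyl-4-methylidenehex-1-yn-3-one | COC#CC(=O)C(=C)C(C)C
F4 | step 11 | (R)-8-[1-(tert-butyldimethylsilyloxy)-2-hydroxy-2-(hydroxymethyl)-3-methylbutyl]-7-methoxy-2H-chromen-2-one (C2′ epimers) | COc1ccc2ccc(=O)oc2c1[C@@H](O[Si](C)(C)C(C)(C)C)C(O)(CO)C(C)C
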